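Readings and results were generated by integration with made-up constants; noise was put on by code.

common to all: starting material 0.10 M

| charge | partner | free catalyst | remark | time |
|---|---|---|---|---|
| theta | 1.8 equiv | 0.11 mol% | run made earlier |  |
| Monday's | 1.80 equiv | 0.12 mol% |  | 50 min |
| Tuesday's | 1.80 equiv | 0.14 mol% |  | 50 min |
| Friday's | 1.80 equiv | 0.17 mol% |  | 50 min |

theta run (percent of the starting material charged)

| time / min | catalyst intermediate A / % | target / % | catalyst intermediate B / % | catalyst intermediate C / % | starting material / % |
|---|---|---|---|---|---|
| 10.0 | 0.3 | 13.4 | 1.0 | 0 | 87.4 |
| 20.0 | 1.7 | 27.3 | 0.1 | 0 | 75.1 |
| 30.0 | 0 | 35.5 | 0.4 | 0 | 63.9 |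
| 40.0 | 0.4 | 46.1 | 0 | 0.6 | 54.8 |
| 50.0 | 0 | 53.9 | 2.0 | 1.9 | 47.3 |

(standard deviation of a reading: 1 percentage point)

- percent here means starting material units held: one resting dimer counts as two
- the numbers in the tables scatter with a standard deviation of 1 percentage point
- reactions considered so far: partner + catalyst intermediate A <-> catalyst intermediate B; catalyst intermediate B <-> by-product + catalyst intermediate C; catalyst intermediate C -> free catalyst + target; 2 catalyst intermediate A <-> resting dimer; starting material + free catalyst -> catalyst intermediate A
- no earlier run changes the charge of free catalyst; that part of a forecast is a guess

* which of these there is most of at the end, counted by the starting material in it, Monday's (catalyst intermediate B / catalyst intermediate A / target / catalyst intermediate C / starting material)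
* which of these there is most of at the end, counted by the starting material in it, Tuesday's (catalyst intermediate B / catalyst intermediate A / target / catalyst intermediate C / starting material)
* which of these there is most of at the end, counted by the starting material in it, Friday's (catalyst intermediate B / catalyst intermediate A / target / catalyst intermediate C / starting material)
* the largest of these amounts at the end, in percent of the starting material charged, Monday's
* the largest of these amounts at the end, in percent of the starting material charged, Tuesday's
* the largest of these amounts at the end, in percent of the starting material charged, Friday's

1. Compare one catalyst round with the gap between readings: the theta run consumed 52.7 % of its charge by 50.0 min on 0.11 mol% of catalyst, so one round takes 6.26 s on average, far shorter than the 10.0 min of the first reading.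

2. Treat the catalyst forms as the fastest rung, in quasi-steady state from the first reading on, and set their whole charge of 0.11 mol% against a scatter of 1 percentage point: their readings are noise, and target simply mirrors the loss of starting material, 53.9 % against that 52.7 %.

3. Take starting material as the next rung and compare its slope early and late: ln([starting material]₀/[starting material]) per minute is 0.0143 min⁻¹ at 20.0 min and 0.0150 min⁻¹ at 50.0 min, which agree within the scatter, so the decay looks pseudo-first-order.

4. Carry that logarithm at the end of the run, the spent exponent, which is 0.749 for the theta run and corresponds to a half-life of 46.3 min, far longer than a round.

5. Put partner on the slowest rung, since 1.8 equiv is charged and the reactions use one per starting material, which makes starting material the limiting reagent.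

6. Scale the exponent with the loading, which is my guess because no earlier run varies the catalyst, and read target as one minus the exponential of minus the exponent: Monday's gives 0.817 and 55.8 %, Tuesday's 0.953 and 61.4 %, Friday's 1.16 and 68.6 %.

7. Set beside this the forecast, which names target for each flask at 55.8 %, 61 % and 68 %, on the ground that “rate should scale roughly linearly with catalyst”.

8. Read the result: target leads in each flask, at 57.3 %, 63.2 % and 70.9 %, and Friday's exponent comes out at 1.24, above my 1.16.

    partner + catalyst intermediate A ⇌ catalyst intermediate B (K = 3.40 M⁻¹, k = 3.40 M⁻¹ s⁻¹)
    catalyst intermediate B ⇌ by-product + catalyst intermediate C (K = 0.280 M, k = 3.40 s⁻¹)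
    catalyst intermediate C → free catalyst + target (k = 2.70 s⁻¹)
    2 catalyst intermediate A ⇌ resting dimer, settled at all times (K = 3600 M⁻¹)
    starting material + free catalyst → catalyst intermediate A (k = 7.40 M⁻¹ s⁻¹)

9. Compare the times in Monday's flask: free catalyst has a half-life of 1.3 s by capture of starting material at 21.8 min, and catalyst intermediate A has 1.7 s by the forward step with partner alone at 50.0 min, both far shorter than the 34 min of starting material by capture at 50.0 min. Catalyst intermediate B is made and used, each step taken net, at a ratio of 1.00 at 50.0 min.

10. Use the exponent on the neighbour, Monday's flask with 0.072 mol% of free catalyst: it becomes 0.490, which gives target 38.7 %, and the computed flask gives 39.8 %, with 60.2 % of the starting material left.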